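## Analysis of the target

The target 29 is a 3-acyltetramic acid whose acyl carbon sits on the quaternary C1 of a cis-fused octalin; in decalin numbering ring A is C1, C2, C3=C4, C4a, C8a and ring B is C4a, C5, C6, C7, C8, C8a. The carbocycle carries five stereocentres (C1, C2, C4a, C6, C8a): the acyl group on C1, the (1E,3E)-pentadienyl group on C2 and both angular hydrogens lie on one face, the C1 methyl and the C6 methyl on the other. The heterocycle is (5S)-5-[(1R)-1-hydroxyethyl], the L-threonine pattern, and C5′ can epimerise under base. Sensitive groups are the conjugated diene, the doubly allylic C2–H, the acidic metal-chelating tricarbonyl and the free secondary hydroxyl. The synthesis is hard first because C8a, the quaternary C1 and C2 are contiguous and all-cis. It is hard second because the remote C6 methyl lies on the concave face of the cis-decalin, where every chair–chair form keeps one 1,3-diaxial contact (C1 against C5 and C7, or C6–CH3 against C4), so this epimer is judged the less stable one and C6 cannot be left to equilibration. The strategy rests on ring B being cis-fused to a ring A whose C3=C4 alkene is next to C4a. With oxygen placed on C7 this is a δ,ε-unsaturated ketone, the product pattern of an oxy-Cope rearrangement of a bicyclo[2.2.2]octenol.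

## Retrosynthetic reasoning

**Tetramic acid ring.** 29 is cut at C3′–C4′ (Lacey–Dieckmann transform) to the β-keto amide 28. This is done last because the enolised tricarbonyl is acidic, chelating and awkward to carry. The forward step must close the ring without epimerising C5′.

**Amide bond.** 28 is cut at N–C(=O) to the β-keto thioester 25 and the L-threonine ester 26 (free base 27). Both heterocycle stereocentres are bought, and a thioester can be aminolysed under neutral, thiophilic activation.

**Two-carbon extension at C1.** 25 is cut between the ketone carbon and its CH2, through the aldol 24, to the aldehyde 21 and the thioacetate 22 (as enolate 23). The aldehyde carbon is on a quaternary centre, so it cannot enolise. 21 comes from the primary alcohol 20.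

**Dienyl chain.** The diene of 20 is cut at C2′–C3′ to the (E)-vinyl iodide 18 and the (E)-propenylboronate 19, so both double-bond geometries come from stereodefined partners. 18 is cut at C1′=C2′ to the aldehyde 17, the open form of lactol 16, which comes from lactone 15. The lactone ties the C1 and C2 carbons together on one face and holds them at different oxidation levels, so partial reduction differentiates them without protecting groups. A one-step Julia–Kocienski olefination of 16 was considered and is kept only as a fallback, because it exposes the epimerisable C2–H of 17 to a basic carbanion and controls the diene geometry less securely.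

**C7 oxygen.** 15 is traced back to ketone 12 by adding a carbonyl at C7. This oxygen is the handle of the rearrangement, and forward it is removed by reduction and radical deoxygenation through 13 and 14.

**Key disconnection.** In 12, C4a–C5 is cut and C7 is rejoined to C3. This gives the bicyclo[2.2.2]octenol 9 through enolate 11 and alkoxide 10. The atom mapping (decalin → bicycle) is: C7 → carbinol C2, C3 → bridgehead C1, C4 → C6, C4a → C5, C8a → C4, C8 → C3, C1 → C8, C2 → C7; C5 and C6 are the isopropenyl CH2 and its central carbon. The cut is made here because the bicycle locks the relative configuration of C1, C2 and C8a and forces cis fusion at C4a. The forward step must deliver the C6=C7 enolate regiospecifically so that C6 can be set by protonation.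

**Carbinol.** 9 is cut at the carbinol–isopropenyl bond to ketone 6 and the isopropenyl Grignard reagent 7 (used as cerium reagent 8). The addition must come from the face of the C5=C6 bridge.

**Bicyclic ketone.** 6 is the resolved form of racemic 5, which comes from the dimethoxy ketone 4 by removal of both methoxy groups. 4 is cut at C1–C7 and C4–C8 (Diels–Alder transform) into the masked o-benzoquinone 3 and the butenolide 2. The dienone 3 is generated from guaiacol 1 by oxidative dearomatisation in the presence of 2, so one operation builds the whole bicycle and 3 is never stored.

## Alternatives that were turned down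

**Alternative 1:** Ring B is disconnected by an intermolecular Diels–Alder reaction across C4a=C8a (bonds C4a–C5 and C8–C8a). The silyloxy diene A2 would add to the lactone-fused cyclohexenone A3 under Me2AlCl or heat to give the silyl enol ether A1.
- For: it is convergent, forms two ring-B bonds at once, and the cis fusion follows from suprafacial addition. A3 could be made in enantioenriched form, so no resolution would be needed. On absolute stereocontrol it is stronger than the chosen route.
- Against: the enone β-carbon C8a is next to the quaternary C1, and the diene must approach on the face of the C1 methyl. A1 carries two ketone-level oxygens (C4 and C7). The C3=C4 alkene must still be made regioselectively from the C4 ketone, with C4a epimerisable next to it. C6 is still unset, as in the chosen route.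
- Comparison: the chosen route delivers C3=C4 in place and leaves only C7 to deoxygenate, at the price of a resolution.

**Alternative 2:** Rings A and B are disconnected together by an intramolecular Diels–Alder reaction (bonds C4a–C8a and C5–C6). The trienone A5 would cyclise to the octalinone lactone A4.
- For: one step builds both rings and sets C6 from the diene geometry. On C6 it is stronger than the chosen route, which depends on a kinetic protonation.
- Against: cis versus trans fusion depends on the endo/exo preference of a tethered enone and is not enforced. The new alkene appears at C7=C8, where the target has none, so it must be hydrogenated and C3=C4 made afterwards from the C4 ketone. A5 needs the quaternary C1 carrying a dienyl group to be set enantioselectively before any ring exists. The lactone carbonyl of A4 sits on the quaternary carbon, where a two-carbon nucleophile must later attack.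
- Comparison: the chosen route fixes the fusion and the C1/C2 relationship by the rigid bicycle and places the alkene correctly; it is weaker only at C6.

**Alternative 3:** Ring A is disconnected at C2–C3 by a cation–olefin cyclisation. Ionisation of the dienyl carbinol A7 with BF3·OEt2 would let its (Z)-vinylsilane attack through the silicon-bearing carbon to give the ester A6.
- For: the dienyl group and the C1 carboxyl are already in place, and silicon dictates the alkene position. After the key step it is the shortest of all the plans.
- Against: C2 is created by attack on a planar pentadienyl cation beside a quaternary carbon whose CH3 and ester differ little in size, so the required cis relationship is not secured. The delocalised cation can be captured at other carbons or lose its E,E geometry. A7 already contains C4a, C6, C8a and the acyclic quaternary C1, so the stereochemical problem is moved, not solved.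
- Comparison: the chosen route sets C1, C2, C4a and C8a through two concerted, stereospecific events.

Key step: step 5

## Remarks before the steps

- Racemic compounds (4, 5) are written with the SMILES of the enantiomer that is carried on.
- Centres that form as mixtures and are destroyed later (C7 in 13 and 14, the lactol carbon of 16, the carbinol of 24) are left undefined.
- Bicycles are numbered as bicyclo[2.2.2]oct-5-en-2-ones: C1 is the bridgehead next to C2 (C=O or carbinol), C3 carries the two methoxy groups or two hydrogens, C4 is the other bridgehead, C5=C6 is the alkene, C7 carries the lactone carbonyl, and C8 carries CH3 and the lactone OCH2. "Endo" means the lactone ring lies under the C5=C6 bridge.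
- Decalins carry the numbering of the target.

## Route

Step 1
Reactants: 1 guaiacol; 2 4-methylfuran-2(5H)-one (large excess)
Product: 4 racemic endo lactone adduct, via masked o-benzoquinone 3 (not isolated)
Conditions: PhI(OAc)2, MeOH, 2 (20 equiv), 1 added slowly over 8 h, rt → 50 °C
Reagents that add atoms: methanol, CO
Why: Oxidative dearomatisation with hypervalent iodine in methanol gives dienone 3, which is trapped as it forms in a Diels–Alder reaction of a masked o-benzoquinone; slow addition of 1 keeps 3 dilute against the large excess of 2 so that cycloaddition can compete with self-dimerisation. The usual ortho/endo preference joins the lactone α-carbon to the dienone carbon next to C=O and puts the lactone under the new alkene, which sets C1, C4, C7 and C8 in the relative sense.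

Step 2
Reactants: 4 adduct
Product: 5 racemic bicyclo[2.2.2]oct-5-en-2-one lactone
Conditions: SmI2 (about 4.5 equiv), THF–MeOH, −78 °C → rt
Reagents that add atoms: none
Why: Single-electron reduction of the α-alkoxy ketone expels each methoxide in turn and methanol protonates the samarium enolate; the lactone and the isolated alkene are not reduced under these conditions.

Step 3
Reactants: 5 racemic ketone
Product: 6 ketone as single enantiomer
Conditions: preparative SFC on a chiral stationary phase (amylose tris(3,5-dimethylphenylcarbamate)), CO2–MeOH
Reagents that add atoms: none
Why: Resolution by chromatography on a chiral phase at the first compact, polar intermediate; the unwanted enantiomer is discarded and the absolute configuration would be confirmed by correlation with the L-threonine-derived amide 28.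

Step 4
Reactants: 6 ketone; 7 isopropenylmagnesium bromide
Product: 9 2-isopropenyl carbinol, via isopropenylcerium dichloride 8 (not isolated)
Conditions: CeCl3, THF, −78 °C
Reagents that add atoms: none
Why: Organocerium 1,2-addition, which suppresses enolisation at C3 and should attack the ketone ahead of the lactone at −78 °C; the reagent should approach C2 past the sp2 C6–H and not past the exo C7–H and C8–CH3, placing the isopropenyl group syn to the C5=C6 bridge.

Step 5
Reactants: 9 carbinol
Product: 12 cis-fused lactone-bridged octalin-7-one, via potassium alkoxide 10 (not isolated), via potassium enolate 11 (not isolated)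
Conditions: KN(SiMe3)2 (1.0 equiv), 18-crown-6, THF, 0 °C → rt; then added to AcOH–THF, −78 °C
Reagents that add atoms: none
Why: Deprotonation gives alkoxide 10, whose oxyanion weakens the adjacent C1–C2 bridgehead bond; the isopropenyl CH2 terminus, held over the C5=C6 bridge, bonds to C5 while C1–C2 breaks in the boat-like six-centre array that the bicycle enforces, giving enolate 11. The closest known reaction type is the anionic oxy-Cope rearrangement of 2-alkenylbicyclo[2.2.2]oct-5-en-2-ols to cis-fused octalones. Ring B closes by this [3,3] sigmatropic shift, which forms C4a–C5, turns the bridged skeleton into the fused one and leaves the alkene at C3=C4. C4a is set suprafacially by the framework: the new bond arrives on the alkene face turned toward the carbinol bridge, the side on which C8 already sits at C8a, so the fusion is cis and its relation to C1 and C2 follows from the endo lactone and exo methyl. C6 is set in the quench: 11 should be protonated from the convex face of the folded octalin, anti to the pseudoaxial C4a–C4 bond that covers the other face, which puts 6-H on the side of the angular hydrogens and the methyl trans to them. The step needs O–H deprotonation ahead of lactone α-C–H deprotonation (one equivalent of base), rearrangement faster than proton exchange between 11 and the allylic C2–H (crown ether, short time), and kinetic protonation (inverse quench into cold acid, no base afterwards) because the wanted C6 epimer is judged the less stable one.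

Step 6
Reactants: 12 ketone
Product: 13 C7 alcohol (epimer mixture at C7)
Conditions: NaBH4, CeCl3·7H2O, MeOH, −78 °C
Reagents that add atoms: none
Why: Luche reduction under cold, near-neutral conditions removes the enolisable carbonyl before C6 can epimerise; the lactone is not reduced and the C7 configuration is of no consequence.

Step 7
Reactants: 13 alcohol
Product: 14 O-phenyl thionocarbonate
Conditions: PhOC(S)Cl, pyridine, DMAP (cat.), CH2Cl2, 0 °C → rt
Reagents that add atoms: O-phenyl chlorothionoformate, S=C(Cl)Oc1ccccc1
Why: Acylation of the secondary alcohol to the radical precursor of a Barton–McCombie deoxygenation without strong base, so the lactone α-centre is safe.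

Step 8
Reactants: 14 thionocarbonate
Product: 15 lactone-bridged 1,6-dimethyl-cis-octalin
Conditions: Bu3SnH, AIBN (cat.), toluene, 100 °C
Reagents that add atoms: none
Why: Barton–McCombie deoxygenation: the stannyl radical adds to C=S, β-scission gives the secondary C7 radical and Bu3SnH reduces it; cyclisation onto C3=C4 would need a strained bridged ring and should not compete, and C6 is untouched.

Step 9
Reactants: 15 lactone
Product: 16 lactol (anomer mixture)
Conditions: i-Bu2AlH, CH2Cl2, −78 °C; aq. potassium sodium tartrate
Reagents that add atoms: none
Why: Partial reduction of the γ-lactone stops at the aluminium hemiacetal, which collapses only on work-up; the C2 carbon is thereby at aldehyde level and the C1 carbon at alcohol level.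

Step 10
Reactants: 16 lactol
Product: 18 (E)-vinyl iodide alcohol, via hydroxy aldehyde 17 (not isolated)
Conditions: CrCl2, CHI3, THF, 0 °C → rt
Reagents that add atoms: iodoform, IC(I)I
Why: Takai iodo-olefination of the open aldehyde form 17; the geminal dichromium reagent adds and eliminates to the (E)-alkene, and the non-basic medium should leave the epimerisable C2–H and the free hydroxyl alone.

Step 11
Reactants: 18 vinyl iodide; 19 (E)-prop-1-enylboronic acid pinacol ester
Product: 20 (1E,3E)-pentadienyl alcohol
Conditions: Pd(PPh3)4 (cat.), K3PO4, THF–H2O, 50 °C
Reagents that add atoms: none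
Why: Suzuki–Miyaura coupling proceeds with retention at both alkenyl partners, so the diene should form as the E,E isomer.

Step 12
Reactants: 20 alcohol
Product: 21 aldehyde
Conditions: Dess–Martin periodinane, NaHCO3, CH2Cl2, 0 °C → rt
Reagents that add atoms: none
Why: Buffered Dess–Martin oxidation of the neopentyl alcohol; the aldehyde carbon is on a quaternary centre and cannot epimerise, and the buffer protects the diene.

Step 13
Reactants: 21 aldehyde; 22 S-tert-butyl thioacetate
Product: 24 β-hydroxy thioester (carbinol epimers), via lithium thioester enolate 23 (not isolated)
Conditions: LiN(i-Pr)2, THF, −78 °C; then 21; aq. NH4Cl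
Reagents that add atoms: none
Why: Aldol addition of a small lithium thioester enolate to a non-enolisable hindered aldehyde; the new carbinol centre is removed in the next step.

Step 14
Reactants: 24 β-hydroxy thioester
Product: 25 β-keto thioester
Conditions: Dess–Martin periodinane, NaHCO3, CH2Cl2, rt
Reagents that add atoms: none
Why: Dess–Martin oxidation of a β-hydroxy thioester to the β-keto thioester, which tolerates the diene and the thioester.

Step 15
Reactants: 25 β-keto thioester; 26 L-threonine methyl ester hydrochloride
Product: 28 β-keto amide, via L-threonine methyl ester 27 (not isolated)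
Conditions: AgOCOCF3 (2.2 equiv), Et3N, THF, 0 °C → rt
Reagents that add atoms: none
Why: Silver-promoted aminolysis of the S-tert-butyl thioester (thiophilic activation) should acylate the amine ahead of the secondary hydroxyl under neutral conditions that keep both threonine centres.

Step 16
Reactants: 28 β-keto amide
Product: 29 target CNP0298257.5
Conditions: KOt-Bu, t-BuOH, rt, short time; then 1 M HCl
Reagents that add atoms: none
Why: Lacey–Dieckmann cyclisation: the stabilised carbanion of the β-keto amide attacks the methyl ester in a 5-exo closure and the tetramate anion is a non-basic sink; a short reaction time limits epimerisation at C5′, and both heterocycle stereocentres come from 26.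

## Compound list

1 | guaiacol (2-methoxyphenol) | COc1ccccc1O | starting material
2 | 4-methylfuran-2(5H)-one | CC1=CC(=O)OC1 | starting material
3 | 6,6-dimethoxycyclohexa-2,4-dien-1-one (masked o-benzoquinone) | COC1(OC)C=CC=CC1=O | intermediate (not isolated)
4 | racemic endo adduct: 3,3-dimethoxy-8-methylbicyclo[2.2.2]oct-5-en-2-one with cis γ-lactone C7–C(=O)–O–CH2–C8 under the C5=C6 bridge, C8 methyl toward the C2–C3 bridge | O=C1C(OC)(OC)[C@H]2C=C[C@@H]1[C@H]3[C@]2(C)COC3=O | intermediate
5 | racemic 8-methylbicyclo[2.2.2]oct-5-en-2-one 7,8-lactone (C3 = CH2) | O=C1C[C@H]2C=C[C@@H]1[C@H]3[C@]2(C)COC3=O | intermediate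
6 | the ketone of 5 as the single enantiomer drawn | O=C1C[C@H]2C=C[C@@H]1[C@H]3[C@]2(C)COC3=O | intermediate
7 | isopropenylmagnesium bromide | CC(=C)[Mg]Br | starting material
8 | isopropenylcerium dichloride | CC(=C)[Ce](Cl)Cl | intermediate (not isolated)
9 | 2-isopropenyl-8-methylbicyclo[2.2.2]oct-5-en-2-ol 7,8-lactone, isopropenyl syn to C5=C6, OH toward the C7–C8 bridge | CC(=C)[C@@]1(O)C[C@H]2C=C[C@@H]1[C@H]3[C@]2(C)COC3=O | intermediate
10 | potassium alkoxide of 9 | CC(=C)[C@@]1([O-])C[C@H]2C=C[C@@H]1[C@H]3[C@]2(C)COC3=O.[K+] | intermediate (not isolated)
11 | potassium C6=C7 enolate of 12 | O=C3[C@H]1C=C[C@@H]2CC(C)=C([O-])C[C@@H]2[C@@]1(C)CO3.[K+] | intermediate (not isolated)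
12 | cis-fused 1,6-dimethyl-7-oxo-octalin (C3=C4) with lactone C2–C(=O)–O–CH2–C1, 6-CH3 trans to H-4a and H-8a | O=C3[C@H]1C=C[C@@H]2C[C@H](C)C(=O)C[C@@H]2[C@@]1(C)CO3 | intermediate
13 | C7 alcohol of 12 (C7 epimers) | O=C3[C@H]1C=C[C@@H]2C[C@H](C)C(O)C[C@@H]2[C@@]1(C)CO3 | intermediate
14 | O-phenyl thionocarbonate of 13 | O=C3[C@H]1C=C[C@@H]2C[C@H](C)C(OC(=S)Oc4ccccc4)C[C@@H]2[C@@]1(C)CO3 | intermediate
15 | lactone-bridged 1,6-dimethyl-cis-octalin (C7 = CH2) | O=C3[C@H]1C=C[C@@H]2C[C@H](C)CC[C@@H]2[C@@]1(C)CO3 | intermediate
16 | lactol of 15 (anomers) | OC3[C@H]1C=C[C@@H]2C[C@H](C)CC[C@@H]2[C@@]1(C)CO3 | intermediate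
17 | 1-(hydroxymethyl)-1,6-dimethyl-cis-octalin-2-carbaldehyde, open form of 16 | O=C[C@H]1C=C[C@@H]2C[C@H](C)CC[C@@H]2[C@@]1(C)CO | intermediate (not isolated)
18 | [2-[(E)-2-iodoethenyl]-1,6-dimethyl-cis-octalin-1-yl]methanol | I/C=C/[C@H]1C=C[C@@H]2C[C@H](C)CC[C@@H]2[C@@]1(C)CO | intermediate
19 | 4,4,5,5-tetramethyl-2-[(E)-prop-1-enyl]-1,3,2-dioxaborolane | C/C=C/B1OC(C)(C)C(C)(C)O1 | starting material
20 | [1,6-dimethyl-2-[(1E,3E)-penta-1,3-dienyl]-cis-octalin-1-yl]methanol | C/C=C/C=C/[C@H]1C=C[C@@H]2C[C@H](C)CC[C@@H]2[C@@]1(C)CO | intermediate
21 | the corresponding C1 carbaldehyde | C/C=C/C=C/[C@H]1C=C[C@@H]2C[C@H](C)CC[C@@H]2[C@@]1(C)C=O | intermediate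
22 | S-tert-butyl thioacetate | CC(=O)SC(C)(C)C | starting material
23 | lithium enolate of 22 | [Li+].C=C([O-])SC(C)(C)C | intermediate (not isolated)
24 | S-tert-butyl 3-hydroxy-3-(decalinyl)propanethioate (carbinol epimers) | C/C=C/C=C/[C@H]1C=C[C@@H]2C[C@H](C)CC[C@@H]2[C@@]1(C)C(O)CC(=O)SC(C)(C)C | intermediate
25 | S-tert-butyl 3-oxo-3-(decalinyl)propanethioate | C/C=C/C=C/[C@H]1C=C[C@@H]2C[C@H](C)CC[C@@H]2[C@@]1(C)C(=O)CC(=O)SC(C)(C)C | intermediate
26 | L-threonine methyl ester hydrochloride | C[C@@H](O)[C@H](N)C(=O)OC.Cl | starting material
27 | L-threonine methyl ester | C[C@@H](O)[C@H](N)C(=O)OC | intermediate (not isolated)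
28 | methyl N-[3-oxo-3-(decalinyl)propanoyl]-L-threoninate | C/C=C/C=C/[C@H]1C=C[C@@H]2C[C@H](C)CC[C@@H]2[C@@]1(C)C(=O)CC(=O)N[C@@H]([C@@H](C)O)C(=O)OC | intermediate
29 | CNP0298257.5, (5S)-3-acyl-5-[(1R)-1-hydroxyethyl]tetramic acid of the cis-octalin | C/C=C/C=C/[C@H]1C=C[C@@H]2C[C@H](C)CC[C@@H]2[C@@]1(C)C(=O)C1=C(O)[C@H]([C@@H](C)O)NC1=O | target

## Step count and least certain steps

Total: 16 steps. Longest linear sequence: 16 steps, from guaiacol 1; compounds 2, 7, 19, 22 and 26 are bought and enter directly.

**Step 5 (key step).** The most likely failure is loss of C6 control. Protonation of enolate 11 may not be face-selective, or the ketone may epimerise to the more stable C6 epimer before reduction. Proton exchange between 11 and the acidic allylic C2–H next to the lactone carbonyl could also scramble C6 and move the ring-A alkene. The fallback sets out from 9 and avoids any free enolate. The carbinol is silylated (Me3SiOTf, 2,6-lutidine) to the trimethylsilyl ether F1. F1 is heated without base (o-dichlorobenzene, about 250 °C, sealed) in a neutral siloxy-Cope rearrangement to the trimethylsilyl enol ether F2. F2 is protonated at −78 °C under reagent control with a Lewis-acid-assisted chiral Brønsted acid (the SnCl4 complex of (R)- or (S)-1,1′-bi-2-naphthol, the antipode chosen to match the substrate). The route is rejoined at 12.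

**Step 1.** The dienophile 2 is trisubstituted and its β-carbon must bond beside the ketal carbon, so self-dimerisation of dienone 3 may outrun the trapping, and endo selectivity may erode if more heat is needed. The fallback sets out from 1 and uses a dienone that does not dimerise and can therefore be isolated and heated. 1 is brominated para to the hydroxyl (N-bromosuccinimide, MeCN, 0 °C) to 4-bromo-2-methoxyphenol F3. F3 is oxidised (PhI(OAc)2, MeOH) to 4-bromo-6,6-dimethoxycyclohexa-2,4-dien-1-one F4, whose bromine blocks the double bond that acts as the 2π partner in dimerisation. F4 is heated with neat 2 for a long time to give the bromo adduct F5. Radical debromination (Bu3SnH, AIBN) rejoins the route at 4.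

**Step 4.** Addition may occur on the face of the C7–C8 bridge, giving a carbinol epimer that cannot rearrange. Enolisation at C3 or attack at the lactone may also consume material. The fallback sets out from 4 and adds the nucleophile before the methoxy groups are removed, when the ketone is non-enolisable and more electrophilic. 4 is resolved on the same chiral phase to its single enantiomer F6. The cerium reagent 8 adds to give the dimethoxy carbinol F7. The same rearrangement and cold protonation give the 8,8-dimethoxy-7-ketone F8. SmI2 then removes both methoxy groups and the route is rejoined at 12.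

**Step 10.** The open aldehyde 17 is present only in low concentration beside lactol 16, so iodo-olefination may be slow, and Lewis-acidic chromium salts may divert the lactol. The fallback sets out from 16 and forms the whole diene in one Julia–Kocienski olefination. 1-Phenyl-1H-tetrazole-5-thiol and (E)-but-2-en-1-ol are joined under Mitsunobu conditions to the sulfide F9. Oxidation (H2O2, (NH4)6Mo7O24) gives the sulfone F10. Its potassium anion (KN(SiMe3)2, 1,2-dimethoxyethane, −60 °C, one extra equivalent of base for the lactol hydroxyl) reacts with 16. The route is rejoined at 20, with any geometric isomers removed on silver nitrate-impregnated silica.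

**Step 16.** The secondary amide closes slowly, so the ester α-centre (C5′) may epimerise before ring closure. The free β-hydroxy amino ester may also undergo retro-aldol cleavage under alkoxide. The fallback sets out from 25 with a masked hydroxyl. 26 is O-silylated (t-BuMe2SiCl, imidazole) to the silyl ether F11. Silver-promoted aminolysis of 25 with F11 gives the amide F12. Lacey–Dieckmann closure gives the silylated tetramic acid F13, from which any C5′ epimer is separable as a diastereomer. HF·pyridine removes the silyl group and the route is rejoined at 29.

## Further compounds

F1 | step 5 | trimethylsilyl ether of carbinol 9 | CC(=C)[C@@]1(O[Si](C)(C)C)C[C@H]2C=C[C@@H]1[C@H]3[C@]2(C)COC3=O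
F2 | step 5 | C6=C7 trimethylsilyl enol ether of ketone 12 | O=C3[C@H]1C=C[C@@H]2CC(C)=C(O[Si](C)(C)C)C[C@@H]2[C@@]1(C)CO3
F3 | step 1 | 4-bromo-2-methoxyphenol | COc1cc(Br)ccc1O
F4 | step 1 | 4-bromo-6,6-dimethoxycyclohexa-2,4-dien-1-one | COC1(OC)C=C(Br)C=CC1=O
F5 | step 1 | racemic 5-bromo analogue of adduct 4 | O=C1C(OC)(OC)[C@H]2C(Br)=C[C@@H]1[C@H]3[C@]2(C)COC3=O
F6 | step 4 | adduct 4 as the single enantiomer drawn | O=C1C(OC)(OC)[C@H]2C=C[C@@H]1[C@H]3[C@]2(C)COC3=O
F7 | step 4 | 3,3-dimethoxy analogue of carbinol 9 | CC(=C)[C@@]1(O)C(OC)(OC)[C@H]2C=C[C@@H]1[C@H]3[C@]2(C)COC3=O
F8 | step 4 | 8,8-dimethoxy analogue of ketone 12 | O=C3[C@H]1C=C[C@@H]2C[C@H](C)C(=O)C(OC)(OC)[C@@H]2[C@@]1(C)CO3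
F9 | step 10 | 5-[(E)-but-2-enylsulfanyl]-1-phenyl-1H-tetrazole | C/C=C/CSc1nnnn1-c1ccccc1
F10 | step 10 | 5-[(E)-but-2-enylsulfonyl]-1-phenyl-1H-tetrazole | C/C=C/CS(=O)(=O)c1nnnn1-c1ccccc1
F11 | step 16 | methyl O-(tert-butyldimethylsilyl)-L-threoninate | C[C@@H](O[Si](C)(C)C(C)(C)C)[C@H](N)C(=O)OC
F12 | step 16 | O-tert-butyldimethylsilyl ether of β-keto amide 28 | C/C=C/C=C/[C@H]1C=C[C@@H]2C[C@H](C)CC[C@@H]2[C@@]1(C)C(=O)CC(=O)N[C@@H]([C@@H](C)O[Si](C)(C)C(C)(C)C)C(=O)OC
F13 | step 16 | O-tert-butyldimethylsilyl ether of target 29 | C/C=C/C=C/[C@H]1C=C[C@@H]2C[C@H](C)CC[C@@H]2[C@@]1(C)C(=O)C1=C(O)[C@H]([C@@H](C)O[Si](C)(C)C(C)(C)C)NC1=O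
A1 | alternative 1 | tricyclic cis-decalin silyl enol ether with C4 ketone | C3[C@H]1CC(=O)[C@@H]2CC(C)=C(O[Si](C)(C)C(C)(C)C)C[C@@H]2[C@@]1(C)C(=O)O3
A2 | alternative 1 | 2-(tert-butyldimethylsilyloxy)-3-methylbuta-1,3-diene | C=C(O[Si](C)(C)C(C)(C)C)C(C)=C
A3 | alternative 1 | lactone-fused cyclohexenone dienophile | C3[C@H]1CC(=O)C=C[C@@]1(C)C(=O)O3
A4 | alternative 2 | tricyclic cis-octalin-4-one lactone with C6 methyl | O1C[C@H]2CC(=O)[C@@H]3C[C@H](C)C=C[C@@H]3[C@@]2(C)C1=O
A5 | alternative 2 | lactone trienone carrying vinyl ketone and (1E,3E)-pentadienyl group | O1C[C@@H](CC(=O)C=C)[C@@](C)(/C=C/C=C/C)C1=O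
A6 | alternative 3 | cis-decalin methyl ester with dienyl at C2 | C/C=C/C=C/[C@H]1C=C[C@@H]2C[C@H](C)CC[C@@H]2[C@@]1(C)C(=O)OC
A7 | alternative 3 | dienyl carbinol with (Z)-vinylsilane on the cyclohexane | C/C=C/C=C/C(O)[C@](C)(C(=O)OC)[C@H]1CC[C@@H](C)C[C@H]1/C=C\[Si](C)(C)C
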